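**Plan**
- Retrosynthetic cuts, in order: the two O–Si bonds; both prenyl C=C bonds (back to allyl, cross-metathesis); C2–C3 of ring C, traced back to the C2–O3 bond of the racemic enol acetal 11 (a 4-methylidene-1,3-benzodioxine); C4=CH2 (lactone methylenation); the acetal bonds C2–O1 and C2–O3 (acid 6 + aldehyde 7); the aryl–allyl bonds at C6 and C8 (double Claisen).
- Forward order: ring A is bought as 2,4,6-trihydroxybenzoic acid and made hexasubstituted first. Ring B is then joined to it through a temporary 1,3-dioxinone ring, ring C arises when that ring rearranges, and allyl becomes prenyl last.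
- Enabling feature: C2 lies between O1 and the para-oxygenated ring B, so it can carry an oxocarbenium (quinone-methide-like) cation. C3 is the α-carbon of the C4 aryl ketone, that is, an enol carbon. Cation and enol can be stored together in one enol acetal ring and released by an acid.
- Stereochemistry: C2 is the only stereocentre, (2S). It is set in step 9 by a chiral counter-anion, stereoconvergently from racemic 11. All later steps are neutral or weakly acidic, so retro-oxa-Michael racemisation has no opening.
- Helpers: an allyl ester (mild release of a decarboxylation-prone acid), allyl in place of prenyl (cannot trap the C2 cation), and two TBS ethers (TBS = tert-butyldimethylsilyl), removed together.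

Key step: step 9

Assumption: no precedent predicts the sense of induction of the chiral acid in step 9, so the catalyst antipode that gives (2S)-12 is used (both derive from the two commercial BINOL enantiomers) and the configuration of 12 is to be confirmed before going on.

Step 1
Reactants: 1 2,4,6-trihydroxybenzoic acid
Product: 2 allyl 2,4,6-trihydroxybenzoate
Conditions: allyl bromide (1.05 equiv), KHCO3, DMF, rt
Reagents that add atoms: allyl bromide, C=CCBr
Why: Bicarbonate deprotonates only the carboxylic acid, so SN2 alkylation of the carboxylate leaves the three phenols free and gives an ester that can later be removed at room temperature without heat or strong base.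

Step 2
Reactants: 2 allyl 2,4,6-trihydroxybenzoate
Product: 3 allyl 2,6-dihydroxy-4-methoxybenzoate
Conditions: MeOH (1.05 equiv), PPh3, DIAD, THF, 0 °C to rt
Reagents that add atoms: methanol, CO
Why: Mitsunobu etherification takes the most acidic and only non-chelated phenol (4-OH, para to the ester), while 2-OH and 6-OH are held in hydrogen bonds to the ester.

Step 3
Reactants: 3 allyl 2,6-dihydroxy-4-methoxybenzoate
Product: 4 allyl 2,6-bis(allyloxy)-4-methoxybenzoate
Conditions: allyl bromide (3 equiv), K2CO3, DMF, 60 °C
Reagents that add atoms: allyl bromide, C=CCBr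
Why: Williamson etherification of both remaining phenols under carbonate conditions, which favour O- over C-allylation.

Step 4
Reactants: 4 allyl 2,6-bis(allyloxy)-4-methoxybenzoate
Product: 5 allyl 3,5-diallyl-2,6-dihydroxy-4-methoxybenzoate
Conditions: N,N-diethylaniline, 195 °C, argon, sealed vessel
Reagents that add atoms: none
Why: In this double aromatic Claisen rearrangement each [3,3] shift can end only at the free ortho carbon (C3 or C5), because the other ortho position carries the ester, so the hexasubstituted ring should form as one regioisomer.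

Step 5
Reactants: 5 allyl 3,5-diallyl-2,6-dihydroxy-4-methoxybenzoate
Product: 6 3,5-diallyl-2,6-dihydroxy-4-methoxybenzoic acid
Conditions: Pd(PPh3)4 (3 mol %), morpholine, THF, rt; cold dilute citric acid work-up; used at once
Reagents that add atoms: none
Why: In this Tsuji–Trost deallylation zerovalent palladium ionises only the allyl carboxylate and morpholine takes up the allyl unit, while C-allyl groups and phenols stay untouched and the acid never sees heat.

Step 6
Reactants: 6 3,5-diallyl-2,6-dihydroxy-4-methoxybenzoic acid; 7 4-(tert-butyldimethylsilyloxy)benzaldehyde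
Product: 9 rac-6,8-diallyl-5-hydroxy-7-methoxy-2-[4-(tert-butyldimethylsilyloxy)phenyl]-4H-1,3-benzodioxin-4-one, via tris(trimethylsilyl) derivative 8 (not isolated)
Conditions: (a) HMDS, THF, rt, evaporate; (b) 7, TMSOTf (15 mol %), CH2Cl2, −78 to −30 °C; pyridine quench, pH 7 buffer, silica gel (the aryl OTMS group falls off)
Reagents that add atoms: hexamethyldisilazane, C[Si](C)(C)N[Si](C)(C)C (its silyl groups stand only in 8)
Why: In this silyl-modified acetalisation of a hydroxy acid (the union half of the Petasis–Ferrier sequence) the silyl ester and one of the two equivalent aryl silyl ethers add to the TMSOTf-activated aldehyde with loss of hexamethyldisiloxane; ring A has no free carbon for Friedel–Crafts attack, and the acetal centre forms racemic, which is harmless.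

Step 7
Reactants: 9 rac-6,8-diallyl-5-hydroxy-7-methoxy-2-[4-(tert-butyldimethylsilyloxy)phenyl]-4H-1,3-benzodioxin-4-one
Product: 10 rac-6,8-diallyl-5-(tert-butyldimethylsilyloxy)-7-methoxy-2-[4-(tert-butyldimethylsilyloxy)phenyl]-4H-1,3-benzodioxin-4-one
Conditions: TBSOTf, 2,6-lutidine, CH2Cl2, 0 °C
Reagents that add atoms: tert-butyldimethylsilyl triflate, CC(C)(C)[Si](C)(C)OS(=O)(=O)C(F)(F)F
Why: The silyl triflate is reactive enough for the chelated, flanked 5-OH, lutidine keeps the acetal free of acid, and the acidic proton must be masked before the titanium reagent is used.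

Step 8
Reactants: 10 rac-6,8-diallyl-5-(tert-butyldimethylsilyloxy)-7-methoxy-2-[4-(tert-butyldimethylsilyloxy)phenyl]-4H-1,3-benzodioxin-4-one
Product: 11 rac-6,8-diallyl-5-(tert-butyldimethylsilyloxy)-7-methoxy-4-methylidene-2-[4-(tert-butyldimethylsilyloxy)phenyl]-4H-1,3-benzodioxine
Conditions: Cp2TiMe2 (3 equiv), toluene/THF, 70 °C, dark; filtration through basic alumina (1% Et3N)
Reagents that add atoms: dimethyltitanocene Cp2TiMe2, [CH3-].[CH3-].[Ti+4].c1cc[cH-]c1.c1cc[cH-]c1
Why: In this Petasis methylenation, as used on 1,3-dioxan-4-ones, Cp2TiMe2 loses methane to give Cp2Ti=CH2, which adds to the only carbonyl group and cycloreverts to the enol ether under non-acidic, non-basic conditions that spare the acetal, silyl ethers and alkenes.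

Step 9
Reactants: 11 rac-6,8-diallyl-5-(tert-butyldimethylsilyloxy)-7-methoxy-4-methylidene-2-[4-(tert-butyldimethylsilyloxy)phenyl]-4H-1,3-benzodioxine
Product: 12 (2S)-6,8-diallyl-5-(tert-butyldimethylsilyloxy)-7-methoxy-2-[4-(tert-butyldimethylsilyloxy)phenyl]chroman-4-one
Conditions: chiral BINOL-derived imidodiphosphorimidate Brønsted acid (IDPi, N-triflyl, 5 mol %), 4 Å MS, toluene (0.02 M), −40 °C; Et3N quench at −40 °C
Reagents that add atoms: none
Why: Proposed new method: the chiral acid HX* hydrogen-bonds to and protonates the enol oxygen O3 of 11, the C2–O3 bond breaks because the cation at C2 is carried by O1 and above all by the para-silyloxy ring B, and the enol carbon C3, still tethered through ring A, attacks C2 to give the C4 ketone and return HX* (a net 1,3 O-to-C shift; protonation at the exocyclic CH2 is reversible and leads back to the same ion pair). The closest known reaction types are the Petasis–Ferrier rearrangement of 4-methylidene-1,3-dioxanes with achiral aluminium Lewis acids such as Me2AlCl, the chiral phosphoric acid catalysed aza-Petasis–Ferrier rearrangement of racemic hemiaminal vinyl ethers, and additions of enol silanes to oxocarbenium ions paired with confined chiral anions; the enantioselective all-oxygen version on a benzo-fused enol acetal is the new element. Ring C closes in the 6-(enolendo)-endo-trig mode while the temporary dioxine ring opens. The C2 configuration of 11 is erased in the planar oxocarbenium ion, return by O-attack is fast and reversible whereas C–C bond formation is irreversible, so both enantiomers of 11 should drain through one ion pair in which the anion, fixed by the enol O–H hydrogen bond and by contact with the cation, covers one face of C2 and thereby sets (2S). The step needs C- over O-alkylation (only the ketone is a thermodynamic sink), productive ionisation (loss of O1 instead of O3 can only re-close because of the tether) and no capture of the cation by other π-systems: ring A has no free carbon, and an allyl group at C8 could give only a primary cation or a seven-membered ring with a secondary cation, whereas a prenyl group would close a six-membered ring to a tertiary cation, which is why the side chains are carried as allyl groups. High dilution and the absence of any achiral acid hold back intermolecular coupling and racemic background reaction.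

Step 10
Reactants: 12 (2S)-6,8-diallyl-5-(tert-butyldimethylsilyloxy)-7-methoxy-2-[4-(tert-butyldimethylsilyloxy)phenyl]chroman-4-one
Product: 13 (2S)-5-(tert-butyldimethylsilyloxy)-7-methoxy-6,8-bis(3-methylbut-2-en-1-yl)-2-[4-(tert-butyldimethylsilyloxy)phenyl]chroman-4-one
Conditions: 2-methyl-2-butene (large excess), second-generation Grubbs catalyst RuCl2(=CHPh)(PCy3)(H2IMes) (2 × 5 mol %), 1,4-benzoquinone (10 mol %), CH2Cl2, 40 °C, sealed tube
Reagents that add atoms: 2-methyl-2-butene, CC=C(C)C
Why: Double olefin cross-metathesis of terminal allylarenes with excess 2-methyl-2-butene is the standard allyl-to-prenyl exchange, is driven by loss of propene, is neutral so that C2 is untouched, and benzoquinone holds back allyl-to-propenyl isomerisation.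

Step 11
Reactants: 13 (2S)-5-(tert-butyldimethylsilyloxy)-7-methoxy-6,8-bis(3-methylbut-2-en-1-yl)-2-[4-(tert-butyldimethylsilyloxy)phenyl]chroman-4-one
Product: 14 (2S)-5-hydroxy-2-(4-hydroxyphenyl)-7-methoxy-6,8-bis(3-methylbut-2-en-1-yl)chroman-4-one (target)
Conditions: HF·pyridine, pyridine, THF, 0 °C
Reagents that add atoms: none
Why: Fluoride-driven cleavage of both aryl silyl ethers in a buffered, weakly acidic medium forms no enolate (so no retro-oxa-Michael racemisation at C2) and is too mild to cyclise a prenyl group onto the freed 5-OH.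

**Compound list**
1 | 2,4,6-trihydroxybenzoic acid | OC(=O)c1c(O)cc(O)cc1O | starting material
2 | allyl 2,4,6-trihydroxybenzoate | C=CCOC(=O)c1c(O)cc(O)cc1O | intermediate
3 | allyl 2,6-dihydroxy-4-methoxybenzoate | C=CCOC(=O)c1c(O)cc(OC)cc1O | intermediate
4 | allyl 2,6-bis(allyloxy)-4-methoxybenzoate | C=CCOC(=O)c1c(OCC=C)cc(OC)cc1OCC=C | intermediate
5 | allyl 3,5-diallyl-2,6-dihydroxy-4-methoxybenzoate | C=CCOC(=O)c1c(O)c(CC=C)c(OC)c(CC=C)c1O | intermediate
6 | 3,5-diallyl-2,6-dihydroxy-4-methoxybenzoic acid | OC(=O)c1c(O)c(CC=C)c(OC)c(CC=C)c1O | intermediate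
7 | 4-(tert-butyldimethylsilyloxy)benzaldehyde | O=Cc1ccc(O[Si](C)(C)C(C)(C)C)cc1 | starting material
8 | trimethylsilyl 3,5-diallyl-4-methoxy-2,6-bis(trimethylsilyloxy)benzoate (not isolated) | C[Si](C)(C)OC(=O)c1c(O[Si](C)(C)C)c(CC=C)c(OC)c(CC=C)c1O[Si](C)(C)C | intermediate
9 | rac-6,8-diallyl-5-hydroxy-7-methoxy-2-[4-(tert-butyldimethylsilyloxy)phenyl]-4H-1,3-benzodioxin-4-one | O=C1OC(c2ccc(O[Si](C)(C)C(C)(C)C)cc2)Oc2c(CC=C)c(OC)c(CC=C)c(O)c21 | intermediate
10 | rac-6,8-diallyl-5-(tert-butyldimethylsilyloxy)-7-methoxy-2-[4-(tert-butyldimethylsilyloxy)phenyl]-4H-1,3-benzodioxin-4-one | O=C1OC(c2ccc(O[Si](C)(C)C(C)(C)C)cc2)Oc2c(CC=C)c(OC)c(CC=C)c(O[Si](C)(C)C(C)(C)C)c21 | intermediate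
11 | rac-6,8-diallyl-5-(tert-butyldimethylsilyloxy)-7-methoxy-4-methylidene-2-[4-(tert-butyldimethylsilyloxy)phenyl]-4H-1,3-benzodioxine | C=C1OC(c2ccc(O[Si](C)(C)C(C)(C)C)cc2)Oc2c(CC=C)c(OC)c(CC=C)c(O[Si](C)(C)C(C)(C)C)c21 | intermediate
12 | (2S)-6,8-diallyl-5-(tert-butyldimethylsilyloxy)-7-methoxy-2-[4-(tert-butyldimethylsilyloxy)phenyl]chroman-4-one | COc1c(CC=C)c(O[Si](C)(C)C(C)(C)C)c2c(c1CC=C)O[C@H](c1ccc(O[Si](C)(C)C(C)(C)C)cc1)CC2=O | intermediate
13 | (2S)-5-(tert-butyldimethylsilyloxy)-7-methoxy-6,8-bis(3-methylbut-2-en-1-yl)-2-[4-(tert-butyldimethylsilyloxy)phenyl]chroman-4-one | COc1c(CC=C(C)C)c(O[Si](C)(C)C(C)(C)C)c2c(c1CC=C(C)C)O[C@H](c1ccc(O[Si](C)(C)C(C)(C)C)cc1)CC2=O | intermediate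
14 | (2S)-5-hydroxy-2-(4-hydroxyphenyl)-7-methoxy-6,8-bis(3-methylbut-2-en-1-yl)chroman-4-one | COc1c(CC=C(C)C)c(O)c2c(c1CC=C(C)C)O[C@H](c1ccc(O)cc1)CC2=O | target

Total step count: 11. Longest linear sequence: 11 steps (1 to 14); aldehyde 7 is bought.

**Steps most likely to fail**

**Step 9.**
- What may go wrong: the anion may discriminate poorly between the two faces of the cation. C–C bond formation may outrun face exchange in the tethered ion pair, so that each enantiomer of 11 keeps a memory of its configuration and enantiomeric purity stays low. The cation may be captured by a second molecule of enol acetal. The product may racemise under acid if the quench is late.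
- Fallback (known chemistry, from 11 back to 12, stereocentre set by C2–aryl bond formation instead): mild hydrolysis of 11 (oxalic acid, wet THF, 0 °C) returns 7 and gives 1-[3,5-diallyl-6-(tert-butyldimethylsilyloxy)-2-hydroxy-4-methoxyphenyl]ethanone F1. Condensation with N,N-dimethylformamide dimethyl acetal (toluene, 90 °C) gives the (E)-enaminone F2. Catalytic TsOH in CH2Cl2 closes this to 6,8-diallyl-5-(tert-butyldimethylsilyloxy)-7-methoxychromen-4-one F3. Asymmetric 1,4-addition of 4-(tert-butyldimethylsilyloxy)phenylboronic acid with [Rh(OH)(cod)]2 and an electron-poor atropisomeric bisphosphine (toluene/H2O, rt, no added base) then gives 12.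

**Step 8.**
- What may go wrong: the bulky titanium methylidene may attack slowly at a carbonyl group flanked by the 5-silyl ether. The very labile enol acetal may rearrange prematurely (racemic) or hydrolyse on titanium residues or during isolation.
- Fallback (from 10 back to 12, without any enol acetal): the lithium enolate of tert-butyl acetate (3 equiv, THF, −78 °C) opens 10 by acyl transfer at C4, releases 7 and gives tert-butyl 3-[3,5-diallyl-6-(tert-butyldimethylsilyloxy)-2-hydroxy-4-methoxyphenyl]-3-oxopropanoate F4. Knoevenagel condensation with 7 (piperidinium acetate, toluene, 4 Å MS) gives the alkylidene β-keto ester F5 (E/Z mixture). A cinchona-derived bifunctional thiourea (10 mol %, toluene, −25 °C) closes O1–C2 by enantioselective oxa-Michael addition to the (2S)-4-oxochromane-3-carboxylate F6. TsOH (toluene, 80 °C) removes the tert-butyl ester with decarboxylation and gives 12.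

**Step 6.**
- What may go wrong: the electron-rich acid may decarboxylate. The hindered phenols may be silylated incompletely. The intermolecular condensation may be slow. The acylal-type product may hydrolyse on work-up.
- Fallback (from 5 back to 9, with the acetal built stepwise on the stable ester and closed intramolecularly): 7 is converted with trimethyl orthoformate (cat. TsOH, MeOH) into its dimethyl acetal F7. Acetyl chloride (cat. ZnBr2, CH2Cl2) turns this into the α-chloro ether 1-[chloro(methoxy)methyl]-4-(tert-butyldimethylsilyloxy)benzene F8, used as a solution. One phenol of 5 is alkylated with it (iPr2NEt, CH2Cl2, 0 °C; the second phenol stays chelated) to give the mixed acetal ester F9. Pd(PPh3)4 and morpholine release the mixed acetal acid F10. Catalytic PPTS with 5 Å MS in toluene exchanges methanol for the neighbouring carboxyl group and gives 9.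

**Further compounds**
F1 | step 9 | 1-[3,5-diallyl-6-(tert-butyldimethylsilyloxy)-2-hydroxy-4-methoxyphenyl]ethanone | CC(=O)c1c(O)c(CC=C)c(OC)c(CC=C)c1O[Si](C)(C)C(C)(C)C
F2 | step 9 | (E)-1-[3,5-diallyl-6-(tert-butyldimethylsilyloxy)-2-hydroxy-4-methoxyphenyl]-3-(dimethylamino)prop-2-en-1-one | CN(C)/C=C/C(=O)c1c(O)c(CC=C)c(OC)c(CC=C)c1O[Si](C)(C)C(C)(C)C
F3 | step 9 | 6,8-diallyl-5-(tert-butyldimethylsilyloxy)-7-methoxychromen-4-one | COc1c(CC=C)c(O[Si](C)(C)C(C)(C)C)c2c(c1CC=C)OC=CC2=O
F4 | step 8 | tert-butyl 3-[3,5-diallyl-6-(tert-butyldimethylsilyloxy)-2-hydroxy-4-methoxyphenyl]-3-oxopropanoate | CC(C)(C)OC(=O)CC(=O)c1c(O)c(CC=C)c(OC)c(CC=C)c1O[Si](C)(C)C(C)(C)C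
F5 | step 8 | tert-butyl 2-[3,5-diallyl-6-(tert-butyldimethylsilyloxy)-2-hydroxy-4-methoxybenzoyl]-3-[4-(tert-butyldimethylsilyloxy)phenyl]acrylate (E/Z mixture) | CC(C)(C)OC(=O)C(=Cc1ccc(O[Si](C)(C)C(C)(C)C)cc1)C(=O)c1c(O)c(CC=C)c(OC)c(CC=C)c1O[Si](C)(C)C(C)(C)C
F6 | step 8 | tert-butyl (2S)-6,8-diallyl-5-(tert-butyldimethylsilyloxy)-7-methoxy-4-oxo-2-[4-(tert-butyldimethylsilyloxy)phenyl]chromane-3-carboxylate (C3 epimers) | COc1c(CC=C)c(O[Si](C)(C)C(C)(C)C)c2c(c1CC=C)O[C@H](c1ccc(O[Si](C)(C)C(C)(C)C)cc1)C(C(=O)OC(C)(C)C)C2=O
F7 | step 6 | 4-(tert-butyldimethylsilyloxy)benzaldehyde dimethyl acetal | COC(OC)c1ccc(O[Si](C)(C)C(C)(C)C)cc1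
F8 | step 6 | 1-[chloro(methoxy)methyl]-4-(tert-butyldimethylsilyloxy)benzene (racemic) | COC(Cl)c1ccc(O[Si](C)(C)C(C)(C)C)cc1
F9 | step 6 | allyl 3,5-diallyl-2-hydroxy-4-methoxy-6-{methoxy[4-(tert-butyldimethylsilyloxy)phenyl]methoxy}benzoate (racemic) | C=CCOC(=O)c1c(O)c(CC=C)c(OC)c(CC=C)c1OC(OC)c1ccc(O[Si](C)(C)C(C)(C)C)cc1
F10 | step 6 | 3,5-diallyl-2-hydroxy-4-methoxy-6-{methoxy[4-(tert-butyldimethylsilyloxy)phenyl]methoxy}benzoic acid (racemic) | OC(=O)c1c(O)c(CC=C)c(OC)c(CC=C)c1OC(OC)c1ccc(O[Si](C)(C)C(C)(C)C)cc1
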